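**Plan**

1. Numbering: C1 = lavandulyl bridgehead, C2–C3–C4 = enol/aroyl/ketone bridge, C5 = prenyl bridgehead, C6 = CMe2, C7 = CH‑prenyl, C8 = CH2, C9 = bridging ketone. The retrosynthesis first cuts C3–aroyl, C5–prenyl and the C7 prenyl C=C, then the ring bonds C9–C1 and C3–C2 together.
2. What allows the double cut: the C9 ketone sits on C5 next to the C4(O)–C3 enol unit, so C9/C5/C4/C3 is a masked vinylketene O=C9=C5–C4(OR)=C3H2. C1=C2(OR)2 is a ketene acetal, and C6–C7–C8 ties C5 to C1, so ring A (C1–C2–C3–C4–C5–C9) and ring B (C1–C8–C7–C6–C5–C9) can close in one intramolecular [4+2].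
3. The vinylketene is stored as a 3‑alkoxycyclobutenone whose alkoxy oxygen is the end of a two‑carbon arm on C7 (a seven‑membered cyclic enol ether); this arm later becomes the CH2–CH of the C7 prenyl group.
4. Forward order: C7 fragment → siloxyalkyne + ketene → fused cyclobutenone → lavandulyl ketone → ketene diethyl acetal → thermal cascade (both carbocycles) → enol ether hydrolysis, arm to prenyl, C5 prenylation, C3 aroylation, deprotection.
5. Stereochemistry: the lavandulyl centre comes from (R)‑lavandulol and C7 from an oxazolidinone‑controlled conjugate allylation. C1 (and hence C5) follows from C7 through the oxygen tether, which can only span C4 and C7 on the endo face and so also fixes the 7‑endo prenyl.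

Key step: step 15

Remark: ketene gas (acetone pyrolysis), (diethoxymethyl)diphenylphosphine oxide, 2,2‑dimethylbut‑3‑ynoic acid and (R)‑lavandulol are taken as purchasable or routinely generated; the lavandulyl centre is never touched, and its descriptor changes from R (14, 15) to S (from 17 on) only through CIP priorities.

Step 1
Reactants: 1 2,2-dimethylbut-3-ynoic acid
Product: 2 2,2-dimethylbut-3-yn-1-ol
Conditions: LiAlH4, Et2O, 0 °C → rt; aq. NaOH work-up
Reagents that add atoms: none
Why: Hydride reduction of a carboxylic acid to the primary alcohol; the isolated terminal alkyne should not be reduced at this temperature.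

Step 2
Reactants: 2 2,2-dimethylbut-3-yn-1-ol
Product: 3 2,2-dimethylbut-3-ynal
Conditions: Dess–Martin periodinane, NaHCO3, CH2Cl2, 0 °C → rt; volatile aldehyde carried on as a solution
Reagents that add atoms: none
Why: Dess–Martin oxidation should stop cleanly at the non‑enolisable neopentyl aldehyde.

Step 3
Reactants: 3 2,2-dimethylbut-3-ynal
Product: 4 (E)-4,4-dimethylhex-2-en-5-ynoic acid
Conditions: malonic acid, pyridine, piperidine (cat.), 80 °C
Reagents that add atoms: malonic acid, OC(=O)CC(=O)O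
Why: Knoevenagel–Doebner condensation with decarboxylation should give the (E)‑enoic acid, since the aldehyde has no α‑hydrogen for self‑condensation.

Step 4
Reactants: 4 (E)-4,4-dimethylhex-2-en-5-ynoic acid; 5 4-benzyloxazolidin-2-one (enantiomer chosen for the C7 configuration of 7)
Product: 6 4-benzyl-3-[(E)-4,4-dimethylhex-2-en-5-ynoyl]oxazolidin-2-one
Conditions: PivCl, Et3N, THF, −20 °C; then 5, LiCl, rt
Reagents that add atoms: none
Why: N‑acylation of the oxazolidinone through the pivaloyl mixed anhydride should install the auxiliary without isomerising the alkene or touching the alkyne.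

Step 5
Reactants: 6 4-benzyl-3-[(E)-4,4-dimethylhex-2-en-5-ynoyl]oxazolidin-2-one
Product: 7 4-benzyl-3-[(S)-3-(2-methylbut-3-yn-2-yl)hex-5-enoyl]oxazolidin-2-one
Conditions: allyltrimethylsilane, TiCl4, CH2Cl2, −78 °C
Reagents that add atoms: allyltrimethylsilane, C=CC[Si](C)(C)C
Why: Hosomi–Sakurai conjugate allylation of the TiCl4‑chelated s‑cis N‑enoyl imide, in which the allylsilane should attack the β‑carbon anti to the benzyl group; the auxiliary is the enantiomer that sets C7 as (S).

Step 6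
Reactants: 7 4-benzyl-3-[(S)-3-(2-methylbut-3-yn-2-yl)hex-5-enoyl]oxazolidin-2-one
Product: 8 (S)-3-(2-methylbut-3-yn-2-yl)hex-5-en-1-ol
Conditions: LiBH4, MeOH (1 equiv), Et2O, 0 °C
Reagents that add atoms: none
Why: Reductive cleavage of the N‑acyl oxazolidinone should give the primary alcohol (the future C7 arm) and return the auxiliary without affecting C7.

Step 7
Reactants: 8 (S)-3-(2-methylbut-3-yn-2-yl)hex-5-en-1-ol
Product: 9 (4S)-3,3-dimethyl-1-(triisopropylsilyloxy)-4-[2-(triisopropylsilyloxy)ethyl]hept-6-en-1-yne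
Conditions: n-BuLi (2.05 equiv), THF, −78 °C; LiOOt-Bu (from t-BuOOH, LiHMDS), −78 → 0 °C; TIPSOTf (excess), −78 °C
Reagents that add atoms: tert-butyl hydroperoxide, CC(C)(C)OO; triisopropylsilyl triflate, CC(C)[Si](OS(=O)(=O)C(F)(F)F)(C(C)C)C(C)C
Why: Oxidation of the lithium acetylide with lithium tert‑butyl peroxide to the lithium ynolate and O‑silylation (ynolate and alkoxide) is the established route from terminal alkynes to siloxyalkynes.

Step 8
Reactants: 9 (4S)-3,3-dimethyl-1-(triisopropylsilyloxy)-4-[2-(triisopropylsilyloxy)ethyl]hept-6-en-1-yne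
Product: 10 2-{(3S)-2-methyl-3-[2-(triisopropylsilyloxy)ethyl]hex-5-en-2-yl}-3-(triisopropylsilyloxy)cyclobut-2-en-1-one
Conditions: ketene (excess, from acetone pyrolysis), CH2Cl2, 0 °C → rt
Reagents that add atoms: ketene, C=C=O
Why: Ketene–siloxyalkyne [2+2] cycloaddition should give the 3‑siloxycyclobutenone, with the nucleophilic alkyne carbon (C5) bonding to the ketene carbonyl carbon (C9) and the O‑bearing carbon (C4) to the ketene CH2 (C3).

Step 9
Reactants: 10 2-{(3S)-2-methyl-3-[2-(triisopropylsilyloxy)ethyl]hex-5-en-2-yl}-3-(triisopropylsilyloxy)cyclobut-2-en-1-one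
Product: 12 (5S)-6,6-dimethyl-5-(prop-2-en-1-yl)-2-oxabicyclo[5.2.0]non-1(7)-en-8-one, via vinylogous acid 11 (not isolated)
Conditions: HF·pyridine, THF–pyridine, 0 °C → rt; then CSA (10 mol%), 4 Å MS, CH2Cl2 (5 mM), 35 °C
Reagents that add atoms: none
Why: Fluoride desilylation followed by acid‑catalysed vinylogous (Fischer‑type) esterification of the symmetrical cyclobutane‑1,3‑dione with its own primary alcohol should close the seven‑membered enol ether under dilution; either carbonyl gives the same product and C‑alkylation cannot occur.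

Step 10
Reactants: 12 (5S)-6,6-dimethyl-5-(prop-2-en-1-yl)-2-oxabicyclo[5.2.0]non-1(7)-en-8-one
Product: 13 2-[(5R)-6,6-dimethyl-8-oxo-2-oxabicyclo[5.2.0]non-1(7)-en-5-yl]acetaldehyde
Conditions: OsO4 (2 mol%), NaIO4, 2,6-lutidine, dioxane–H2O, rt
Reagents that add atoms: osmium tetroxide (cat.), O=[Os](=O)(=O)=O; sodium periodate, [Na+].[O-]I(=O)(=O)=O
Why: Lemieux–Johnson cleavage should be selective for the monosubstituted alkene, the tetrasubstituted push–pull double bond of the vinylogous ester being inert to OsO4.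

Step 11
Reactants: 14 (R)-lavandulol
Product: 15 (R)-lavandulyl iodide [(2R)-1-iodo-5-methyl-2-(prop-1-en-2-yl)hex-4-ene]
Conditions: PPh3, I2, imidazole, CH2Cl2, 0 °C
Reagents that add atoms: iodine, II
Why: Appel iodination of the primary alcohol; the adjacent stereocentre is not involved.

Step 12
Reactants: 13 2-[(5R)-6,6-dimethyl-8-oxo-2-oxabicyclo[5.2.0]non-1(7)-en-5-yl]acetaldehyde; 15 (R)-lavandulyl iodide
Product: 17 (5R)-5-[(4S)-2-hydroxy-7-methyl-4-(prop-1-en-2-yl)oct-6-en-1-yl]-6,6-dimethyl-2-oxabicyclo[5.2.0]non-1(7)-en-8-one (carbinol epimers), via lavandulyllithium 16 (not isolated)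
Conditions: 15, t-BuLi (2.1 equiv), Et2O, −78 °C; then 13, THF, −78 °C; aq. NH4Cl
Reagents that add atoms: none
Why: Iodine–lithium exchange at −78 °C should give the homoallylic lithium reagent without rearrangement, and its 1,2‑addition to the aldehyde is far faster than attack on the hindered vinylogous ester carbonyl; the new carbinol centre is uncontrolled and is removed in step 13.

Step 13
Reactants: 17 (5R)-5-[(4S)-2-hydroxy-7-methyl-4-(prop-1-en-2-yl)oct-6-en-1-yl]-6,6-dimethyl-2-oxabicyclo[5.2.0]non-1(7)-en-8-one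
Product: 18 (5R)-6,6-dimethyl-5-[(4S)-7-methyl-2-oxo-4-(prop-1-en-2-yl)oct-6-en-1-yl]-2-oxabicyclo[5.2.0]non-1(7)-en-8-one
Conditions: Dess–Martin periodinane, NaHCO3, CH2Cl2, 0 °C → rt
Reagents that add atoms: none
Why: Dess–Martin oxidation of the secondary alcohol under buffered conditions should leave the vinylogous ester and the alkenes untouched.

Step 14
Reactants: 18 (5R)-6,6-dimethyl-5-[(4S)-7-methyl-2-oxo-4-(prop-1-en-2-yl)oct-6-en-1-yl]-2-oxabicyclo[5.2.0]non-1(7)-en-8-one
Product: 20 (5S)-5-[(4S)-2-(diethoxymethylidene)-7-methyl-4-(prop-1-en-2-yl)oct-6-en-1-yl]-6,6-dimethyl-2-oxabicyclo[5.2.0]non-1(7)-en-8-one, via hydroxy phosphine oxide adduct 19 (not isolated)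
Conditions: (EtO)2CHP(O)Ph2, LDA, THF, −100 °C; 18, −100 → −78 °C; then KOt-Bu, −78 → 0 °C; filtration through basic alumina (Et3N-doped hexane), used at once
Reagents that add atoms: (diethoxymethyl)diphenylphosphine oxide, CCOC(OCC)P(=O)(c1ccccc1)c1ccccc1
Why: Horner–Wittig olefination with the lithiated dialkoxymethyl phosphine oxide and potassium‑induced loss of diphenylphosphinate is the known route from ketones to ketene O,O‑acetals; the dialkyl ketone should react in preference to the hindered vinylogous ester carbonyl.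

Step 15
Reactants: 20 (5S)-5-[(4S)-2-(diethoxymethylidene)-7-methyl-4-(prop-1-en-2-yl)oct-6-en-1-yl]-6,6-dimethyl-2-oxabicyclo[5.2.0]non-1(7)-en-8-one
Product: 22 2,2-diethoxy-6,6-dimethyl-1-lavandulyl-bicyclo[3.3.1]non-4-en-9-one whose C4 enol oxygen is joined by CH2CH2 to C7 on the endo face, via vinylketene 21 (not isolated)
Conditions: toluene (2 mM), 2,6-di-tert-butyl-4-methylpyridine (0.3 equiv), 110 °C, base-washed glassware, Ar
Reagents that add atoms: none
Why: Proposed new method: thermal 4π‑electrocyclic opening of the fused 3‑alkoxycyclobutenone should give vinylketene 21, whose C9=C5–C4=C3 unit is held s‑cis as a 1,2‑bis(exocyclic) diene on the seven‑membered enol‑ether ring; the nucleophilic ketene‑acetal carbon C1 then attacks the ketene carbon C9 and the dienolate terminus C3 bonds to the dialkoxycarbenium carbon C2 (concerted‑asynchronous or through the zwitterion), a type 2 intramolecular [4+2] with the tether on the internal diene carbon C5. The closest known reactions are type 2 intramolecular Diels–Alder reactions that give bridgehead alkenes, and the trapping of cyclobutenone‑derived vinylketenes by ynol ethers and other electron‑rich π partners. Ring B (C1–C8–C7–C6–C5–C9) closes by 6‑exo attack of the enol‑exo carbon C1 on the ketene C=O, and ring A (C1–C2–C3–C4–C5–C9) by 6‑(enolendo)‑exo attack of the dienolate γ‑carbon C3 on C2, leaving C9 as the ketone and C4=C5 as the bridgehead enol ether. C1 is the only new stereocentre and is dictated by C7: the C7 arm is bound through the enol‑ether oxygen to C4, so the three‑carbon bridge can form only on the face of ring B that carries this arm, which at the same time makes the arm the endo substituent. The step needs [4+2] rather than [2+2] closure and intramolecular rather than intermolecular capture: the O,O‑dialkyl ketene acetal has no transferable group, so the zwitterion can only form a C–C bond or revert; the bridged cyclobutanone is more strained and, as a donor–acceptor cyclobutane, can reopen to the same zwitterion; and high dilution disfavours dimerisation.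

Step 16
Reactants: 22 tricyclic bridgehead enol ether (product of step 15)
Product: 24 2-ethoxy-7-endo-(2-hydroxyethyl)-6,6-dimethyl-1-lavandulylbicyclo[3.3.1]non-2-ene-4,9-dione, via keto ketal alcohol 23 (not isolated)
Conditions: PPTS (cat.), THF–H2O (10:1), 0 °C; then DBU, CH2Cl2, rt
Reagents that add atoms: water, O
Why: Enol ether hydrolysis then E1cB elimination: the strained bridgehead enol ether should be protonated at C5 from its only open (exo) face (C5–H fixed by the bicycle) far faster than the neopentyl ketal hydrolyses, releasing the C7 arm as the alcohol, and loss of ethanol from the β‑keto ketal can only give the vinylogous ester with OEt on C2 and the ketone on C4.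

Step 17
Reactants: 24 2-ethoxy-7-endo-(2-hydroxyethyl)-6,6-dimethyl-1-lavandulylbicyclo[3.3.1]non-2-ene-4,9-dione
Product: 25 2-(2-ethoxy-6,6-dimethyl-1-lavandulyl-4,9-dioxobicyclo[3.3.1]non-2-en-7-endo-yl)acetaldehyde
Conditions: Dess–Martin periodinane, NaHCO3, CH2Cl2, 0 °C
Reagents that add atoms: none
Why: Dess–Martin oxidation of the primary alcohol to the aldehyde under neutral conditions.

Step 18
Reactants: 25 2-(2-ethoxy-6,6-dimethyl-1-lavandulyl-4,9-dioxobicyclo[3.3.1]non-2-en-7-endo-yl)acetaldehyde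
Product: 26 2-ethoxy-6,6-dimethyl-7-endo-(3-methylbut-2-en-1-yl)-1-lavandulylbicyclo[3.3.1]non-2-ene-4,9-dione
Conditions: i-PrPPh3I, n-BuLi, THF, 0 °C; then 25, −78 → 0 °C
Reagents that add atoms: isopropyltriphenylphosphonium iodide, CC(C)[P+](c1ccccc1)(c1ccccc1)c1ccccc1.[I-]
Why: Wittig olefination with the non‑stabilised isopropylidene ylide should turn the endo CH2CHO arm into the prenyl group, the aldehyde reacting far faster than the hindered C9 ketone or the vinylogous ester.

Step 19
Reactants: 26 2-ethoxy-6,6-dimethyl-7-endo-(3-methylbut-2-en-1-yl)-1-lavandulylbicyclo[3.3.1]non-2-ene-4,9-dione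
Product: 27 2-ethoxy-6,6-dimethyl-5,7-bis(3-methylbut-2-en-1-yl)-1-lavandulylbicyclo[3.3.1]non-2-ene-4,9-dione
Conditions: LDA, THF, −78 °C; prenyl bromide, −78 → −40 °C
Reagents that add atoms: prenyl bromide, CC(C)=CCBr
Why: Bridgehead lithiation–alkylation: LDA deprotonation of the bridgehead flanked by the C4 and C9 carbonyls, followed by SN2 prenylation, is established for enol ethers of bicyclo[3.3.1]nonane‑2,4,9‑triones, and the configuration at C5 is fixed by the bicycle.

Step 20
Reactants: 28 3-hydroxybenzoic acid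
Product: 29 tert-butyldimethylsilyl 3-(tert-butyldimethylsilyloxy)benzoate
Conditions: TBSCl (2.2 equiv), imidazole, DMF, rt
Reagents that add atoms: tert-butyldimethylsilyl chloride, CC(C)(C)[Si](C)(C)Cl
Why: Standard silylation of both the phenol and the carboxylic acid.

Step 21
Reactants: 29 tert-butyldimethylsilyl 3-(tert-butyldimethylsilyloxy)benzoate
Product: 30 3-(tert-butyldimethylsilyloxy)benzoyl chloride
Conditions: (COCl)2, DMF (cat.), CH2Cl2, 0 °C → rt
Reagents that add atoms: oxalyl chloride, O=C(Cl)C(=O)Cl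
Why: Vilsmeier‑type activation converts a silyl ester directly into the acid chloride under neutral conditions, leaving the aryl silyl ether intact.

Step 22
Reactants: 27 2-ethoxy-6,6-dimethyl-5,7-bis(3-methylbut-2-en-1-yl)-1-lavandulylbicyclo[3.3.1]non-2-ene-4,9-dione; 30 3-(tert-butyldimethylsilyloxy)benzoyl chloride
Product: 31 3-[3-(tert-butyldimethylsilyloxy)benzoyl]-2-ethoxy-6,6-dimethyl-5,7-bis(3-methylbut-2-en-1-yl)-1-lavandulylbicyclo[3.3.1]non-2-ene-4,9-dione
Conditions: LiTMP (from TMP, n-BuLi), THF, −78 °C; then 30, −78 °C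
Reagents that add atoms: none
Why: Vinylic α‑lithiation of the β‑alkoxy enone at C3 with the hindered amide base and C‑acylation with the aroyl chloride, as practised on this class of bicyclic vinylogous esters.

Step 23
Reactants: 31 3-[3-(tert-butyldimethylsilyloxy)benzoyl]-2-ethoxy-6,6-dimethyl-5,7-bis(3-methylbut-2-en-1-yl)-1-lavandulylbicyclo[3.3.1]non-2-ene-4,9-dione
Product: 32 CNP0103487.1
Conditions: LiOH, dioxane–H2O, 80 °C; then 1 M HCl
Reagents that add atoms: lithium hydroxide, [Li+].[OH-]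
Why: Addition–elimination hydrolysis: hydroxide should add to C2 and expel ethoxide, and also cleave the aryl silyl ether, giving the enolised 2‑acyl‑1,3‑diketone after acidification.

**Compound list**

1 | 2,2-dimethylbut-3-ynoic acid | C#CC(C)(C)C(=O)O | starting material
2 | 2,2-dimethylbut-3-yn-1-ol | C#CC(C)(C)CO | intermediate
3 | 2,2-dimethylbut-3-ynal | C#CC(C)(C)C=O | intermediate
4 | (E)-4,4-dimethylhex-2-en-5-ynoic acid | C#CC(C)(C)/C=C/C(=O)O | intermediate
5 | 4-benzyloxazolidin-2-one (single enantiomer; structures 5–7 do not show its hand) | O=C1NC(Cc2ccccc2)CO1 | starting material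
6 | 4-benzyl-3-[(E)-4,4-dimethylhex-2-en-5-ynoyl]oxazolidin-2-one | C#CC(C)(C)/C=C/C(=O)N1C(=O)OCC1Cc1ccccc1 | intermediate
7 | 4-benzyl-3-[(S)-3-(2-methylbut-3-yn-2-yl)hex-5-enoyl]oxazolidin-2-one | C=CC[C@@H](CC(=O)N1C(=O)OCC1Cc1ccccc1)C(C)(C)C#C | intermediate
8 | (S)-3-(2-methylbut-3-yn-2-yl)hex-5-en-1-ol | C=CC[C@@H](CCO)C(C)(C)C#C | intermediate
9 | (4S)-3,3-dimethyl-1-(triisopropylsilyloxy)-4-[2-(triisopropylsilyloxy)ethyl]hept-6-en-1-yne | C=CC[C@@H](CCO[Si](C(C)C)(C(C)C)C(C)C)C(C)(C)C#CO[Si](C(C)C)(C(C)C)C(C)C | intermediate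
10 | 2-{(3S)-2-methyl-3-[2-(triisopropylsilyloxy)ethyl]hex-5-en-2-yl}-3-(triisopropylsilyloxy)cyclobut-2-en-1-one | C=CC[C@@H](CCO[Si](C(C)C)(C(C)C)C(C)C)C(C)(C)C1=C(O[Si](C(C)C)(C(C)C)C(C)C)CC1=O | intermediate
11 | 3-hydroxy-2-[(3S)-3-(2-hydroxyethyl)-2-methylhex-5-en-2-yl]cyclobut-2-en-1-one | C=CC[C@@H](CCO)C(C)(C)C1=C(O)CC1=O | intermediate (not isolated)
12 | (5S)-6,6-dimethyl-5-(prop-2-en-1-yl)-2-oxabicyclo[5.2.0]non-1(7)-en-8-one | C=CC[C@@H](CCOC1=C2C(=O)C1)C2(C)C | intermediate
13 | 2-[(5R)-6,6-dimethyl-8-oxo-2-oxabicyclo[5.2.0]non-1(7)-en-5-yl]acetaldehyde | O=CC[C@@H](CCOC1=C2C(=O)C1)C2(C)C | intermediate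
14 | (R)-lavandulol | C=C(C)[C@@H](CC=C(C)C)CO | starting material
15 | (R)-lavandulyl iodide | C=C(C)[C@@H](CC=C(C)C)CI | intermediate
16 | lavandulyllithium (configuration of 15 retained) | C=C(C)[C@@H](CC=C(C)C)C[Li] | intermediate (not isolated)
17 | (5R)-5-[(4S)-2-hydroxy-7-methyl-4-(prop-1-en-2-yl)oct-6-en-1-yl]-6,6-dimethyl-2-oxabicyclo[5.2.0]non-1(7)-en-8-one, carbinol epimers | C=C(C)[C@@H](CC=C(C)C)CC(O)C[C@@H](CCOC1=C2C(=O)C1)C2(C)C | intermediate
18 | (5R)-6,6-dimethyl-5-[(4S)-7-methyl-2-oxo-4-(prop-1-en-2-yl)oct-6-en-1-yl]-2-oxabicyclo[5.2.0]non-1(7)-en-8-one | C=C(C)[C@@H](CC=C(C)C)CC(=O)C[C@@H](CCOC1=C2C(=O)C1)C2(C)C | intermediate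
19 | β-hydroxy(diethoxy)methyl diphenylphosphine oxide adduct of 18 (as its alkoxide, epimers at the carbinol carbon) | C=C(C)[C@@H](CC=C(C)C)CC(O)(C[C@@H](CCOC1=C2C(=O)C1)C2(C)C)C(OCC)(OCC)P(=O)(c1ccccc1)c1ccccc1 | intermediate (not isolated)
20 | (5S)-5-[(4S)-2-(diethoxymethylidene)-7-methyl-4-(prop-1-en-2-yl)oct-6-en-1-yl]-6,6-dimethyl-2-oxabicyclo[5.2.0]non-1(7)-en-8-one (ketene diethyl acetal) | C=C(C)[C@@H](CC=C(C)C)CC(=C(OCC)OCC)C[C@@H](CCOC1=C2C(=O)C1)C2(C)C | intermediate
21 | vinylketene: [4,4-dimethyl-2-methylideneoxepan-3-ylidene]methanone bearing the ketene-acetal side chain of 20 at ring C5 | C=C(C)[C@@H](CC=C(C)C)CC(=C(OCC)OCC)C[C@@H](CCOC(=C)C1=C=O)C1(C)C | intermediate (not isolated)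
22 | 2,2-diethoxy-6,6-dimethyl-1-lavandulylbicyclo[3.3.1]non-4-en-9-one with the C4 enol oxygen bridged by CH2CH2 to C7 (endo); C1 and C7 as in 32 | C=C(C)[C@@H](CC=C(C)C)C[C@@]12C[C@@H](CCOC(CC1(OCC)OCC)=C4C2=O)C4(C)C | intermediate
23 | 2,2-diethoxy-7-endo-(2-hydroxyethyl)-6,6-dimethyl-1-lavandulylbicyclo[3.3.1]nonane-4,9-dione | C=C(C)[C@@H](CC=C(C)C)C[C@@]12C[C@@H](CCO)C(C)(C)[C@@H](C(=O)CC1(OCC)OCC)C2=O | intermediate (not isolated)
24 | 2-ethoxy-7-endo-(2-hydroxyethyl)-6,6-dimethyl-1-lavandulylbicyclo[3.3.1]non-2-ene-4,9-dione | C=C(C)[C@@H](CC=C(C)C)C[C@@]12C[C@@H](CCO)C(C)(C)[C@@H](C(=O)C=C1OCC)C2=O | intermediate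
25 | 2-(2-ethoxy-6,6-dimethyl-1-lavandulyl-4,9-dioxobicyclo[3.3.1]non-2-en-7-endo-yl)acetaldehyde | C=C(C)[C@@H](CC=C(C)C)C[C@@]12C[C@@H](CC=O)C(C)(C)[C@@H](C(=O)C=C1OCC)C2=O | intermediate
26 | 2-ethoxy-6,6-dimethyl-7-endo-(3-methylbut-2-en-1-yl)-1-lavandulylbicyclo[3.3.1]non-2-ene-4,9-dione | C=C(C)[C@@H](CC=C(C)C)C[C@@]12C[C@@H](CC=C(C)C)C(C)(C)[C@@H](C(=O)C=C1OCC)C2=O | intermediate
27 | 2-ethoxy-6,6-dimethyl-5,7-bis(3-methylbut-2-en-1-yl)-1-lavandulylbicyclo[3.3.1]non-2-ene-4,9-dione (ring centres as in 32) | C=C(C)[C@@H](CC=C(C)C)C[C@@]12C[C@@H](CC=C(C)C)C(C)(C)[C@@](CC=C(C)C)(C(=O)C=C1OCC)C2=O | intermediate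
28 | 3-hydroxybenzoic acid | O=C(O)c1cccc(O)c1 | starting material
29 | tert-butyldimethylsilyl 3-(tert-butyldimethylsilyloxy)benzoate | CC(C)(C)[Si](C)(C)OC(=O)c1cccc(O[Si](C)(C)C(C)(C)C)c1 | intermediate
30 | 3-(tert-butyldimethylsilyloxy)benzoyl chloride | CC(C)(C)[Si](C)(C)Oc1cccc(C(=O)Cl)c1 | intermediate
31 | 3-[3-(tert-butyldimethylsilyloxy)benzoyl]-2-ethoxy-6,6-dimethyl-5,7-bis(3-methylbut-2-en-1-yl)-1-lavandulylbicyclo[3.3.1]non-2-ene-4,9-dione | C=C(C)[C@@H](CC=C(C)C)C[C@@]12C[C@@H](CC=C(C)C)C(C)(C)[C@@](CC=C(C)C)(C(=O)C(C(=O)c3cccc(O[Si](C)(C)C(C)(C)C)c3)=C1OCC)C2=O | intermediate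
32 | CNP0103487.1: (1R,5R,7R)-2-hydroxy-3-(3-hydroxybenzoyl)-6,6-dimethyl-5,7-bis(3-methylbut-2-en-1-yl)-1-[(2S)-5-methyl-2-(prop-1-en-2-yl)hex-4-en-1-yl]bicyclo[3.3.1]non-2-ene-4,9-dione | C=C(C)[C@@H](CC=C(C)C)C[C@@]12C[C@@H](CC=C(C)C)C(C)(C)[C@@](CC=C(C)C)(C(=O)C(C(=O)c3cccc(O)c3)=C1O)C2=O | target

**Step count**

Total: 23 steps. Longest linear sequence: 20 steps (1 → 32 through steps 1–10, 12–19, 22, 23).

**Steps most likely to fail**

Step 15 (key step). The vinylketene may form but the second C–C bond may not close: the zwitterion could collapse to the bridged [2+2] cyclobutanone, the ketene could dimerise, or the ketene acetal could be lost to adventitious protonation. The fallback closes the rings one after the other by known ketene and enolate chemistry, setting out from 20 and returning at 24.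
- Mild aqueous acid should turn the ketene acetal into ethyl ester F1.
- LDA/TBSCl should give ketene silyl acetal F2.
- Heating in toluene opens the cyclobutenone; the ketene should C‑acylate the silyl ketene acetal with silyl transfer (a known reaction type), closing ring B only and giving silyl dienol ether F3.
- Dilute HCl should cleave both enol ethers to the 2‑acetylcyclohexanone ester F4, with the hydroxyethyl arm free.
- KOt‑Bu should close ring A by Claisen condensation of the acetyl enolate onto the ester, giving trione F5.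
- O‑ethylation (EtI, Cs2CO3) and separation from the regioisomer should give 24.

In this variant the tether is cleaved before ring A closes, so the C7 → C1 relay is lost and the 7‑exo diastereomer must be removed at F5.

Step 14. The lithiated phosphine oxide may act as a base towards the enolisable ketone, or the moisture‑sensitive O,O‑ketene acetal may hydrolyse during isolation. The fallback uses a sulfur donor alkene that is stable on the bench, setting out from 18 and returning at 24.
- Peterson olefination of 18 with lithiated bis(methylthio)(trimethylsilyl)methane should give ketene dithioacetal F6.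
- The same thermal cascade should give the tricyclic bis(methylthio) ketal F7.
- PPTS/wet THF should hydrolyse the bridgehead enol ether to keto alcohol F8.
- DBU should eliminate methanethiol to give the vinylogous thioester F9.
- NaOEt/EtOH should exchange SMe for OEt by addition–elimination, giving 24.

Step 19. The bridgehead carbanion next to the C6 gem‑dimethyl group may form slowly or be alkylated slowly, so that proton return or lithiation at C3 competes. The fallback traps the anion with a small electrophile and makes the C–C bond by a radical, setting out from 26 and returning at 27.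
- LDA with TMSCl in situ, then I2, should give bridgehead iodide F10.
- Allyltributylstannane/AIBN (benzene, 80 °C) should give the C5‑allyl compound F11; the exo‑directed bridgehead radical cannot reach the endo C7 side chain.
- Cross‑metathesis with 2‑methylbut‑2‑ene (second‑generation Ru catalyst) should convert allyl into prenyl, giving 27.

**Further compounds**

F1 | step 15 | ethyl 2-lavandulyl-3-[(5S)-6,6-dimethyl-8-oxo-2-oxabicyclo[5.2.0]non-1(7)-en-5-yl]propanoate (α-epimers) | C=C(C)[C@@H](CC=C(C)C)CC(C(=O)OCC)C[C@@H](CCOC1=C2C(=O)C1)C2(C)C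
F2 | step 15 | O-ethyl O-(tert-butyldimethylsilyl) ketene acetal of F1 | C=C(C)[C@@H](CC=C(C)C)CC(=C(OCC)O[Si](C)(C)C(C)(C)C)C[C@@H](CCOC1=C2C(=O)C1)C2(C)C
F3 | step 15 | ring-B silyl dienol ether: ethyl 1-lavandulyl-2-(tert-butyldimethylsilyloxy)cyclohex-2-ene-1-carboxylate fused through C3/C4 to the 2-methylideneoxepane (C1 epimers) | C=C(C)[C@@H](CC=C(C)C)CC3(C(=O)OCC)C[C@@H](CCOC(=C)C1=C3O[Si](C)(C)C(C)(C)C)C1(C)C
F4 | step 15 | ethyl 3-acetyl-5-(2-hydroxyethyl)-4,4-dimethyl-1-lavandulyl-2-oxocyclohexane-1-carboxylate (epimers at C1 and C3) | C=C(C)[C@@H](CC=C(C)C)CC1(C(=O)OCC)C[C@@H](CCO)C(C)(C)C(C(C)=O)C1=O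
F5 | step 15 | 2-hydroxy-7-endo-(2-hydroxyethyl)-6,6-dimethyl-1-lavandulylbicyclo[3.3.1]non-2-ene-4,9-dione (enolised trione) | C=C(C)[C@@H](CC=C(C)C)C[C@@]12C[C@@H](CCO)C(C)(C)[C@@H](C(=O)C=C1O)C2=O
F6 | step 14 | ketene bis(methylthio)acetal analogue of 20 | C=C(C)[C@@H](CC=C(C)C)CC(=C(SC)SC)C[C@@H](CCOC1=C2C(=O)C1)C2(C)C
F7 | step 14 | 2,2-bis(methylthio) analogue of 22 | C=C(C)[C@@H](CC=C(C)C)C[C@@]12C[C@@H](CCOC(CC1(SC)SC)=C4C2=O)C4(C)C
F8 | step 14 | 7-endo-(2-hydroxyethyl)-6,6-dimethyl-2,2-bis(methylthio)-1-lavandulylbicyclo[3.3.1]nonane-4,9-dione | C=C(C)[C@@H](CC=C(C)C)C[C@@]12C[C@@H](CCO)C(C)(C)[C@@H](C(=O)CC1(SC)SC)C2=O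
F9 | step 14 | 7-endo-(2-hydroxyethyl)-6,6-dimethyl-2-(methylthio)-1-lavandulylbicyclo[3.3.1]non-2-ene-4,9-dione | C=C(C)[C@@H](CC=C(C)C)C[C@@]12C[C@@H](CCO)C(C)(C)[C@@H](C(=O)C=C1SC)C2=O
F10 | step 19 | 2-ethoxy-5-iodo-6,6-dimethyl-7-endo-(3-methylbut-2-en-1-yl)-1-lavandulylbicyclo[3.3.1]non-2-ene-4,9-dione | C=C(C)[C@@H](CC=C(C)C)C[C@@]12C[C@@H](CC=C(C)C)C(C)(C)[C@@](I)(C(=O)C=C1OCC)C2=O
F11 | step 19 | 5-allyl-2-ethoxy-6,6-dimethyl-7-endo-(3-methylbut-2-en-1-yl)-1-lavandulylbicyclo[3.3.1]non-2-ene-4,9-dione | C=C(C)[C@@H](CC=C(C)C)C[C@@]12C[C@@H](CC=C(C)C)C(C)(C)[C@@](CC=C)(C(=O)C=C1OCC)C2=O
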